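Numbering used throughout: decalin carbons C1–C10 (ring A = C1–C5, C10; ring B = C5–C10), quinone carbons primed. In this numbering the target is (5R,8R,9S,10R).

## Structural features

The target is a trans-fused decalin with a methylidene at C4, methyl groups at C5, C8 and C9, and a CH2 link from C9 to C3′ of a 2′-hydroxy-5′-methoxy-1,4-benzoquinone. Four contiguous stereocentres (C5 quaternary, C10, C9 quaternary, C8) lie along one edge of ring B. The three methyl groups are on one face, H10 is on the other, and the C5 and C9 methyls are 1,3-diaxial. The hydroxyquinone is a vinylogous acid, a Michael acceptor and an oxidant, so it cannot pass through organometallic, ylide or hydrazine steps and must be carried as an arene. The exocyclic alkene can migrate into ring A under acid. Ring B holds no functional group in the target, so whatever activates bond formation there must be erased afterwards. The real difficulty is the C8–C9 bond: a tertiary centre joined to a quaternary one that carries two groups of similar size (methyl, arylmethyl), set against quaternary C5. The key step uses the adjacency of C8 and C9 in ring B: with C6 as a ketone and the C9 methyl as a formyl group, C8–C9 is the bond of a 1,5-dicarbonyl (Michael) retron, and one Wolff–Kishner operation later removes both carbonyls.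

## Logic of the disconnections

27 ⇒ 26. The C2′ hydroxyl is traced back to a methyl ether. The free vinylogous acid is released last because it is acidic and electrophilic. The gain is a quinone with two like substituents. The demand is that hydrolysis picks the methoxy group beside the side chain and spares the exocyclic alkene.

26 ⇒ 25. The two quinone carbonyls are returned to aryl methyl ethers. The arene is inert to the organometallic, hydride, ylide and hydrazine steps the route needs. The gain is a symmetric aryl group. The demand is an oxidative demethylation that leaves the 1,1-disubstituted alkene alone.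

25 ⇒ 24 ⇒ 23 ⇒ 22. The C4=CH2 bond is cut (carbonyl olefination) and the C4 carbonyl is taken back to a protected alcohol. C4 must be oxygenated from the start, because it is the carbonyl that generates the C5 enolate. The gain is that the acid-sensitive alkene is absent from all earlier stages. The demands are methylenation next to quaternary C5 and a C4 protecting group that survives hot hydroxide.

22 ⇒ 20. The C6 methylene and the C9 methyl are returned to a C6 ketone and a C9 formyl group, with no skeletal cut. Their 1,5-relationship creates the retron for the next cut. The demand is that two hindered carbonyls go to the hydrocarbon level in one operation without ring B opening.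

20 ⇒ 17. The C8–C9 bond is cut and ring B opens. This is the bond between the α-carbon of the formyl group and the β-carbon of the C6 enone. The gain is the loss of one ring and two stereocentres, including the quaternary C9, and 17 can be a C9 epimer mixture. The demand is a 6-endo closure that puts the formyl carbon axial and the C8 methyl equatorial.

17 ⇒ 16 ⇒ 15 ⇒ 13. Only functional groups change: enone and aldehyde come from an allylic and a primary alcohol, and the primary C–O bond comes from anti-Markovnikov hydration of a C9=CH2 alkene. The gain is a compound with no carbonyl and no C9 stereocentre. The demands are that hydroboration chooses the 1,1-disubstituted alkene over the (E)-propenyl group, and that the C4 and C6 oxygens carry different protecting groups.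

13 ⇒ 12 ⇒ 11 ⇒ 10. The C4 ether goes back to the ketone and the C6 silyl ether to the aldol hydroxyl. The hydroxyl is capped first because a β-hydroxy ketone with a quaternary α-carbon is prone to retro-aldol cleavage. The order of the steps is what differentiates the two oxygens.

10 ⇒ 4 + 5 + 6. Two bonds on adjacent carbons are cut: C9–C10 (conjugate addition) and C5–C6 (aldol). C10 is β and C5 is α to the C4 carbonyl, and absolute configuration enters here. The gain is three achiral pieces. The demands are catalyst control at C10, trapping anti to the new substituent, and a regiodefined enolate.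

4 ⇒ 1 + 2. The aryl–CH2 bond is cut. The arene is lithiated between two methoxy groups and the electrophile is an allylic bromide that keeps its vinylic bromide. The demand is substitution at the allylic position only.

## Other disconnections considered

Alternative 1: The cut removes C5–C10 and C3–C4 together and opens both rings to the acyclic triene A1, in which only C8 and C9 are stereogenic. In the forward direction Et2AlCl would bind the ester and drive an intramolecular Diels–Alder reaction of the trisubstituted (E)-enoate onto the terminal (E)-diene, giving the trans-fused octalin ester A2.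
- In its favour: two rings, two C–C bonds and the C4, C5 and C10 centres arise in one operation. The suprafacial addition transfers the enoate geometry to the C4/C5 relationship, and the ester carbon is already the future methylidene carbon.
- Against it here: the dienophile is β,β-disubstituted and must create quaternary C5, while the diene terminus C10 hangs on quaternary C9, so both reacting ends are congested. Trienes of this tether length have little built-in preference between cis and trans fusion. Facial control would rest on the methyl/arylmethyl difference at C9. A1 also needs an open-chain tertiary/quaternary pair, which is harder to make than the same pair formed in a chair.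
- After the cycloaddition the C1=C2 alkene must be hydrogenated and the ester turned into the methylidene by reduction and a selenoxide-type elimination.
- Comparison: in bonds and rings formed per step this alternative is the better plan, and it needs no protecting group and no carbonyl removal in ring B. Mechanistically the chosen plan is easier to defend, because the ring A stereocentres exist before the key step and allow one chair only. Overall step counts should be similar once A1 is made.

Alternative 2: No ring bond is cut. The C9 methyl is returned to C10 and the C5 methyl to C4, which leads to the ent-drimane tertiary alcohol A3. In the forward direction ionisation at C8 (BF3·OEt2 or a confined strong Brønsted acid) should start four suprafacial 1,2-shifts, each anti to the one before (H9 to C8, the C10 methyl to C9, H5 to C10, a C4 methyl to C5). Loss of a proton from the remaining C4 methyl would give the arene A4, which is identical with 25.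
- In its favour: the shifts are stereospecific, so the configuration of A3 maps onto all four centres of the target. The skeleton of A3 is a regular drimane, and A4 is two steps from 27.
- Against it here: every cation on the path (C8, C9, C10, C5, C4) has its own proton-loss channels, and at the end loss of H3 to the ring alkene competes with the wanted, less substituted exocyclic alkene. The electron-rich aryl group is within reach of the C8 and C10 cations and can trap them by Friedel–Crafts closure. The required ent series is the mirror image of the abundant natural drimane and labdane pool, so A3 needs an enantioselective synthesis of its own.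
- Comparison: on step economy this alternative is clearly the better plan, and in its endgame it is the equal of the chosen one (same last two steps). On control the chosen plan is stronger, since each stereocentre is set in a separate step and not by one cascade that must be selective at five branch points.

Alternative 3: The cut is C5–C6, and ring A is traced back to a 2-methylphenol. The bromide A5 carries the C8/C9 pair on a chain attached to the arene carbon that becomes C10. With KOtBu in tert-butanol the phenoxide would attack the primary bromide through its methyl-bearing ortho carbon (6-exo-tet), giving the cyclohexa-2,4-dienone A6.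
- In its favour: ring A comes from a simple aromatic. O-alkylation would need an eight-membered ring and should not compete, and the protic medium favours C-alkylation. The carbonyl of A6 already sits at C4, so the methylidene is one Wittig step away with no protecting group and no redox change at C4. On this point the alternative is better than the chosen plan.
- Against it here: the unsubstituted para carbon (C1) is also six atoms from the bromide, and alkylation there followed by rearomatisation is an irreversible drain. The new quaternary C5 must form with the right sense relative to C9, again a methyl/arylmethyl distinction. The C10 configuration is postponed to a reduction of the dienone, where the trans fusion is not assured. A5 contains a benzylic quaternary stereocentre beside a tertiary one on an open chain, ortho to a methyl group, which is a hard problem in itself.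
- Comparison: after the key step this alternative is shorter. Before it the chosen plan is simpler, because its stereocentres are built on a ring from a catalytic asymmetric addition. Both plans face the same methyl/arylmethyl question at one quaternary centre, but the chosen plan answers it with ring A already in place.

Key step: step 9

Remarks on the chemistry:
- The C4 oxygen is carried as a methoxymethyl (MOM) ether. A silyl ether there is unlikely to survive hydroxide in glycol at 200 °C, and its loss before the hindered C6 hydrazone forms would expose a β-hydroxy ketone to retro-aldol cleavage.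
- The C6 hydroxyl is capped as a triethylsilyl ether before the C4 ketone is reduced. Without this the two secondary hydroxyls cannot be told apart.
- Assumption: hydride adds to the C4 ketone anti to the axial C5 methyl, so the C4 oxygen is drawn cis to that methyl (4R). This centre is destroyed in step 12 and either epimer would serve.
- Compounds 10–16 are mixtures at the carbinol carbon C6, and 15–17 are mixtures at C9. These centres are drawn without configuration.
- The formyl group of 20 occupies the site of the C9 methyl of 27. The C9 descriptor changes from R (20) to S (22) only because the priorities change.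

## Steps

Step 1
Reactants: 1 1,2,4,5-tetramethoxybenzene; 2 2,3-dibromoprop-1-ene
Product: 4 3-(2-bromoprop-2-en-1-yl)-1,2,4,5-tetramethoxybenzene, via aryllithium 3 (not isolated)
Conditions: n-BuLi, TMEDA, THF, 0 °C; then CuBr·SMe2 (10 mol%), 2, −78 °C → rt
Reagents that add atoms: none
Why: Directed ortho-lithiation takes place at the ring C–H flanked by two methoxy groups, and the aryllithium displaces the allylic bromide of 2 in a copper-catalysed allylic substitution (SN2 and SN2′ give the same product); the vinylic C–Br bond does not react and is kept for step 2.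

Step 2
Reactants: 4 bromoalkene; 5 2-methylcyclohex-2-en-1-one; 6 (E)-but-2-enal
Product: 10 (2S,3R)-2-[(E)-1-hydroxybut-2-en-1-yl]-2-methyl-3-[3-(2,3,5,6-tetramethoxyphenyl)prop-1-en-2-yl]cyclohexan-1-one (ketol; both carbinol epimers), via alkenyllithium 7 (not isolated), via alkenylalane 8 (not isolated), via aluminium enolate 9 (not isolated)
Conditions: t-BuLi (2 equiv), Et2O, −78 °C; Me2AlCl, −78 → −30 °C; Cu(OTf)2 (5 mol%), BINOL-derived N,N-bis(1-phenylethyl)phosphoramidite (10 mol%), 5, −30 °C; then 6, −78 → −40 °C; aq. NH4Cl
Reagents that add atoms: none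
Why: Bromine–lithium exchange and transmetalation give the alkenyl(dimethyl)alane, whose alkenyl group is transferred in preference to methyl in a copper-catalysed asymmetric conjugate addition (the divalent copper salt is reduced in the flask to the active monovalent copper–phosphoramidite complex); the ligand antipode is chosen so that C10 forms with the R configuration. The regiodefined enolate 9 then adds to the aldehyde carbon of 6 (aldol, closed six-membered transition state) on the face anti to the new C10 substituent, which sets quaternary C5 with the C5–C6 and C10–C9 bonds trans; the carbinol centre is not controlled and is erased in step 8.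

Step 3
Reactants: 10 ketol
Product: 11 (2S,3R)-2-methyl-3-[3-(2,3,5,6-tetramethoxyphenyl)prop-1-en-2-yl]-2-[(E)-1-(triethylsilyloxy)but-2-en-1-yl]cyclohexan-1-one
Conditions: Et3SiOTf, 2,6-lutidine, CH2Cl2, −78 °C
Reagents that add atoms: triethylsilyl trifluoromethanesulfonate, CC[Si](CC)(CC)OS(=O)(=O)C(F)(F)F
Why: Silylation of the secondary allylic alcohol with a silyl triflate and a hindered pyridine base at low temperature; it blocks retro-aldol cleavage and marks the C6 oxygen as the one to be released later.

Step 4
Reactants: 11 silyloxy ketone
Product: 12 (1R,2R,3R)-2-methyl-3-[3-(2,3,5,6-tetramethoxyphenyl)prop-1-en-2-yl]-2-[(E)-1-(triethylsilyloxy)but-2-en-1-yl]cyclohexan-1-ol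
Conditions: NaBH4, MeOH/THF, 0 °C → rt
Reagents that add atoms: none
Why: Borohydride reduction of the ketone; with the C5–C6 and C10–C9 bonds equatorial the C5 methyl is axial, so hydride should enter anti to it (axial attack) and give the equatorial 4R alcohol. The protic medium protonates the alkoxide at once, which prevents silyl migration from the C6 oxygen.

Step 5
Reactants: 12 alcohol
Product: 13 (1R,2R,3R)-1-(methoxymethoxy)-2-methyl-3-[3-(2,3,5,6-tetramethoxyphenyl)prop-1-en-2-yl]-2-[(E)-1-(triethylsilyloxy)but-2-en-1-yl]cyclohexane
Conditions: MOMCl, i-Pr2NEt, Bu4NI (cat.), CH2Cl2, 0 → 40 °C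
Reagents that add atoms: chloromethyl methyl ether, COCCl
Why: Acetal ether formation through the small, reactive methoxymethyl cation tolerates the neopentyl-type alcohol; the MOM ether is stable to fluoride, boranes, amine/acid and hot hydroxide.

Step 6
Reactants: 13 diene
Product: 15 2-[(1R,2R,3R)-3-(methoxymethoxy)-2-methyl-2-[(E)-1-(triethylsilyloxy)but-2-en-1-yl]cyclohexyl]-3-(2,3,5,6-tetramethoxyphenyl)propan-1-ol (both C9 epimers), via alkylborane 14 (not isolated)
Conditions: 9-BBN, THF, 0 → 50 °C; then NaOH (aq), H2O2, 0 °C → rt
Reagents that add atoms: hydrogen peroxide, OO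
Why: Hydroboration–oxidation; the bulky dialkylborane adds boron to the CH2 end of the 1,1-disubstituted alkene much faster than to the internal (E)-alkene, which is further shielded by quaternary C5 and the silyl ether, and alkaline peroxide replaces boron by hydroxyl. C9 becomes stereogenic without control, which does no harm because step 9 passes through a C9-planar enamine.

Step 7
Reactants: 15 primary alcohol
Product: 16 (E)-1-[(1S,2R,6R)-6-[1-hydroxy-3-(2,3,5,6-tetramethoxyphenyl)propan-2-yl]-2-(methoxymethoxy)-1-methylcyclohexyl]but-2-en-1-ol
Conditions: Bu4NF, THF, 0 °C → rt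
Reagents that add atoms: none
Why: Fluoride cleaves the only silyl ether in the molecule; the MOM ether is not affected.

Step 8
Reactants: 16 diol
Product: 17 (2E)-1-[(1R,2R,6R)-2-(methoxymethoxy)-1-methyl-6-[1-oxo-3-(2,3,5,6-tetramethoxyphenyl)propan-2-yl]cyclohexyl]but-2-en-1-one (keto-aldehyde; both C9 epimers)
Conditions: DMP (1,1,1-triacetoxy-1,1-dihydro-1,2-benziodoxol-3(1H)-one), NaHCO3, CH2Cl2, 0 °C → rt
Reagents that add atoms: none
Why: Periodinane oxidation of the allylic secondary alcohol and the primary alcohol in one operation gives the (E)-enone and the aldehyde without over-oxidation; the buffer protects the MOM ether, and epimerisation at C9 is of no concern.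

Step 9
Reactants: 17 keto-aldehyde
Product: 20 (1R,2R,4aR,5R,8aR)-5-(methoxymethoxy)-2,4a-dimethyl-4-oxo-1-[(2,3,5,6-tetramethoxyphenyl)methyl]decahydronaphthalene-1-carbaldehyde, via enamine 18 (not isolated), via iminium acetate 19 (not isolated)
Conditions: pyrrolidine (0.5 equiv), AcOH (0.5 equiv), CH2Cl2, rt; aqueous work-up
Reagents that add atoms: none
Why: Pyrrolidine condenses with the aldehyde to the trisubstituted enamine 18, which erases the C9 configuration so that both epimers pass through one nucleophile; its C9 adds to C8 of the enone, proton transfer gives the keto iminium salt 19, and hydrolysis releases 20 and the amine. The closest known reaction type is the amine-mediated intramolecular Michael addition of an aldehyde to an enone (an intramolecular Stork enamine reaction), which also creates quaternary carbons from α-branched aldehydes. Ring B closes in the 6-endo-trig mode, because the enone carbon C7 and the carbonyl C6 lie inside the new ring; this needs the s-trans conformer of the (E)-enone, which is accessible since C8 carries only hydrogen cis to C6. C8 is controlled by the single chair that the trans-diequatorial C5–C6 and C10–C9 bonds of ring A allow: in it the E geometry leaves the C8 methyl equatorial, with H8 on the face of H10. C9 is controlled by which enamine face bonds: the site beside quaternary C5 (the future axial position, syn to the C5 methyl) accepts the flat =CH–N carbon with its hydrogen turned inward far more easily than the arylmethyl group, which therefore sits beside H10 and becomes equatorial. The step needs chemoselectivity (condensation at the aldehyde and not at the hindered enone carbonyl), regioselectivity (aldol closure of C9 onto C6 would give a four-membered ring and is excluded) and the diastereoselectivity just described. The product is quaternary at C9 and cannot epimerise.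

Step 10
Reactants: 20 decalin keto-aldehyde
Product: 22 3-{[(1S,2R,4aR,5R,8aR)-5-(methoxymethoxy)-1,2,4a-trimethyldecahydronaphthalen-1-yl]methyl}-1,2,4,5-tetramethoxybenzene, via bis-hydrazone 21 (not isolated)
Conditions: N2H4·H2O, diethylene glycol, 130 °C; then KOH, 200 °C
Reagents that add atoms: none
Why: Wolff–Kishner reduction in the Huang–Minlon procedure: both carbonyls are converted to hydrazones before base is added, then hydroxide-induced loss of N2 gives the C6 methylene and the C9 methyl. No stereocentre is touched, the two carbonyls sit 1,4 across a chair so a cyclic azine is disfavoured, and the MOM and aryl ethers are stable to base.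

Step 11
Reactants: 22 MOM ether
Product: 23 (1R,4aR,5S,6R,8aR)-5,6,8a-trimethyl-5-[(2,3,5,6-tetramethoxyphenyl)methyl]decahydronaphthalen-1-ol
Conditions: HCl (conc.), MeOH, 50 °C
Reagents that add atoms: none
Why: Acid-catalysed acetal exchange with methanol removes the MOM group; at this stage the molecule has no alkene or other acid-sensitive group.

Step 12
Reactants: 23 alcohol
Product: 24 (4aR,5S,6R,8aR)-5,6,8a-trimethyl-5-[(2,3,5,6-tetramethoxyphenyl)methyl]octahydronaphthalen-1(2H)-one
Conditions: DMP, CH2Cl2, rt
Reagents that add atoms: none
Why: Periodinane oxidation of the hindered secondary alcohol to the C4 ketone, which removes the temporary C4 stereocentre.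

Step 13
Reactants: 24 ketone
Product: 25 3-{[(1S,2R,4aR,8aR)-1,2,4a-trimethyl-5-methylidenedecahydronaphthalen-1-yl]methyl}-1,2,4,5-tetramethoxybenzene
Conditions: Ph3PCH3Br, KOtBu, toluene, 90 °C
Reagents that add atoms: methyltriphenylphosphonium bromide, C[P+](c1ccccc1)(c1ccccc1)c1ccccc1.[Br-]
Why: Wittig methylenation with the unstabilised ylide at elevated temperature, as a ketone next to a quaternary carbon requires; neither α-carbon is a stereocentre that could epimerise (C5 is quaternary, C3 is a methylene).

Step 14
Reactants: 25 tetramethoxyarene
Product: 26 2,5-dimethoxy-3-{[(1S,2R,4aR,8aR)-1,2,4a-trimethyl-5-methylidenedecahydronaphthalen-1-yl]methyl}cyclohexa-2,5-diene-1,4-dione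
Conditions: (NH4)2Ce(NO3)6, MeCN/H2O, 0 °C
Reagents that add atoms: water, O
Why: Oxidative demethylation: two one-electron oxidations by tetravalent cerium, with attack of water at the ipso carbons and loss of methanol, turn one para pair of methoxy groups into the quinone carbonyls. By the symmetry of the aryl group either para pair gives the same 2,5-dimethoxyquinone, and the isolated alkene should not be oxidised at 0 °C.

Step 15
Reactants: 26 dimethoxyquinone
Product: 27 2-hydroxy-5-methoxy-3-{[(1S,2R,4aR,8aR)-1,2,4a-trimethyl-5-methylidenedecahydronaphthalen-1-yl]methyl}cyclohexa-2,5-diene-1,4-dione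
Conditions: HClO4 (70% aq.), THF, 0 °C → rt, short contact
Reagents that add atoms: water, O
Why: Acid-catalysed hydrolysis of a vinylogous ester (addition of water, loss of methanol); the C2′ methoxy group is pushed out of the quinone plane by the side chain, is the less stabilised vinylogous ester and should be cleaved first, while the coplanar C5′ methoxy group stays. Any ortho-quinone isomer from step 14 converges on 27 by the same hydrolysis and tautomerisation.

## Compound list

1 | 1,2,4,5-tetramethoxybenzene | COc1cc(OC)c(OC)cc1OC | starting material
2 | 2,3-dibromoprop-1-ene | C=C(Br)CBr | starting material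
3 | (2,3,5,6-tetramethoxyphenyl)lithium | [Li]c1c(OC)c(OC)cc(OC)c1OC | intermediate
4 | 3-(2-bromoprop-2-en-1-yl)-1,2,4,5-tetramethoxybenzene | C=C(Br)Cc1c(OC)c(OC)cc(OC)c1OC | intermediate
5 | 2-methylcyclohex-2-en-1-one | CC1=CCCCC1=O | starting material
6 | (E)-but-2-enal | C/C=C/C=O | starting material
7 | [3-(2,3,5,6-tetramethoxyphenyl)prop-1-en-2-yl]lithium | [Li]C(=C)Cc1c(OC)c(OC)cc(OC)c1OC | intermediate
8 | dimethyl[3-(2,3,5,6-tetramethoxyphenyl)prop-1-en-2-yl]alane | C[Al](C)C(=C)Cc1c(OC)c(OC)cc(OC)c1OC | intermediate
9 | dimethylaluminium (3R)-2-methyl-3-[3-(2,3,5,6-tetramethoxyphenyl)prop-1-en-2-yl]cyclohex-1-en-1-olate | C[Al](C)OC1=C(C)[C@@H](C(=C)Cc2c(OC)c(OC)cc(OC)c2OC)CCC1 | intermediate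
10 | (2S,3R)-2-[(E)-1-hydroxybut-2-en-1-yl]-2-methyl-3-[3-(2,3,5,6-tetramethoxyphenyl)prop-1-en-2-yl]cyclohexan-1-one, both carbinol epimers | O=C1CCC[C@H](C(=C)Cc2c(OC)c(OC)cc(OC)c2OC)[C@@]1(C)C(O)/C=C/C | intermediate
11 | (2S,3R)-2-methyl-3-[3-(2,3,5,6-tetramethoxyphenyl)prop-1-en-2-yl]-2-[(E)-1-(triethylsilyloxy)but-2-en-1-yl]cyclohexan-1-one | O=C1CCC[C@H](C(=C)Cc2c(OC)c(OC)cc(OC)c2OC)[C@@]1(C)C(O[Si](CC)(CC)CC)/C=C/C | intermediate
12 | (1R,2R,3R)-2-methyl-3-[3-(2,3,5,6-tetramethoxyphenyl)prop-1-en-2-yl]-2-[(E)-1-(triethylsilyloxy)but-2-en-1-yl]cyclohexan-1-ol | O[C@@H]1CCC[C@H](C(=C)Cc2c(OC)c(OC)cc(OC)c2OC)[C@@]1(C)C(O[Si](CC)(CC)CC)/C=C/C | intermediate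
13 | (1R,2R,3R)-1-(methoxymethoxy)-2-methyl-3-[3-(2,3,5,6-tetramethoxyphenyl)prop-1-en-2-yl]-2-[(E)-1-(triethylsilyloxy)but-2-en-1-yl]cyclohexane | COCO[C@@H]1CCC[C@H](C(=C)Cc2c(OC)c(OC)cc(OC)c2OC)[C@@]1(C)C(O[Si](CC)(CC)CC)/C=C/C | intermediate
14 | 9-[2-[(1R,2R,3R)-3-(methoxymethoxy)-2-methyl-2-[(E)-1-(triethylsilyloxy)but-2-en-1-yl]cyclohexyl]-3-(2,3,5,6-tetramethoxyphenyl)propyl]-9-borabicyclo[3.3.1]nonane | COCO[C@@H]1CCC[C@H](C(CB2C3CCCC2CCC3)Cc2c(OC)c(OC)cc(OC)c2OC)[C@@]1(C)C(O[Si](CC)(CC)CC)/C=C/C | intermediate
15 | 2-[(1R,2R,3R)-3-(methoxymethoxy)-2-methyl-2-[(E)-1-(triethylsilyloxy)but-2-en-1-yl]cyclohexyl]-3-(2,3,5,6-tetramethoxyphenyl)propan-1-ol, both C9 epimers | COCO[C@@H]1CCC[C@H](C(CO)Cc2c(OC)c(OC)cc(OC)c2OC)[C@@]1(C)C(O[Si](CC)(CC)CC)/C=C/C | intermediate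
16 | (E)-1-[(1S,2R,6R)-6-[1-hydroxy-3-(2,3,5,6-tetramethoxyphenyl)propan-2-yl]-2-(methoxymethoxy)-1-methylcyclohexyl]but-2-en-1-ol | COCO[C@@H]1CCC[C@H](C(CO)Cc2c(OC)c(OC)cc(OC)c2OC)[C@@]1(C)C(O)/C=C/C | intermediate
17 | (2E)-1-[(1R,2R,6R)-2-(methoxymethoxy)-1-methyl-6-[1-oxo-3-(2,3,5,6-tetramethoxyphenyl)propan-2-yl]cyclohexyl]but-2-en-1-one, both C9 epimers | COCO[C@@H]1CCC[C@H](C(C=O)Cc2c(OC)c(OC)cc(OC)c2OC)[C@@]1(C)C(=O)/C=C/C | intermediate
18 | (2E)-1-[(1R,2R,6R)-2-(methoxymethoxy)-1-methyl-6-[1-(pyrrolidin-1-yl)-3-(2,3,5,6-tetramethoxyphenyl)prop-1-en-2-yl]cyclohexyl]but-2-en-1-one | COCO[C@@H]1CCC[C@H](C(=CN2CCCC2)Cc2c(OC)c(OC)cc(OC)c2OC)[C@@]1(C)C(=O)/C=C/C | intermediate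
19 | 1-{[(1R,2R,4aR,5R,8aR)-5-(methoxymethoxy)-2,4a-dimethyl-4-oxo-1-[(2,3,5,6-tetramethoxyphenyl)methyl]decahydronaphthalen-1-yl]methylidene}pyrrolidin-1-ium acetate | COCO[C@@H]1CCC[C@@H]2[C@@](C=[N+]3CCCC3)(Cc3c(OC)c(OC)cc(OC)c3OC)[C@H](C)CC(=O)[C@@]12C.CC(=O)[O-] | intermediate
20 | (1R,2R,4aR,5R,8aR)-5-(methoxymethoxy)-2,4a-dimethyl-4-oxo-1-[(2,3,5,6-tetramethoxyphenyl)methyl]decahydronaphthalene-1-carbaldehyde | COCO[C@@H]1CCC[C@@H]2[C@@](C=O)(Cc3c(OC)c(OC)cc(OC)c3OC)[C@H](C)CC(=O)[C@@]12C | intermediate
21 | bis-hydrazone of 20 (C6 ketone and C9 formyl group) | COCO[C@@H]1CCC[C@@H]2[C@@](C=NN)(Cc3c(OC)c(OC)cc(OC)c3OC)[C@H](C)CC(=NN)[C@@]12C | intermediate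
22 | 3-{[(1S,2R,4aR,5R,8aR)-5-(methoxymethoxy)-1,2,4a-trimethyldecahydronaphthalen-1-yl]methyl}-1,2,4,5-tetramethoxybenzene | COCO[C@@H]1CCC[C@@H]2[C@@](C)(Cc3c(OC)c(OC)cc(OC)c3OC)[C@H](C)CC[C@@]12C | intermediate
23 | (1R,4aR,5S,6R,8aR)-5,6,8a-trimethyl-5-[(2,3,5,6-tetramethoxyphenyl)methyl]decahydronaphthalen-1-ol | O[C@@H]1CCC[C@@H]2[C@@](C)(Cc3c(OC)c(OC)cc(OC)c3OC)[C@H](C)CC[C@@]12C | intermediate
24 | (4aR,5S,6R,8aR)-5,6,8a-trimethyl-5-[(2,3,5,6-tetramethoxyphenyl)methyl]octahydronaphthalen-1(2H)-one | O=C1CCC[C@@H]2[C@@](C)(Cc3c(OC)c(OC)cc(OC)c3OC)[C@H](C)CC[C@@]12C | intermediate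
25 | 3-{[(1S,2R,4aR,8aR)-1,2,4a-trimethyl-5-methylidenedecahydronaphthalen-1-yl]methyl}-1,2,4,5-tetramethoxybenzene | C=C1CCC[C@@H]2[C@@](C)(Cc3c(OC)c(OC)cc(OC)c3OC)[C@H](C)CC[C@@]12C | intermediate
26 | 2,5-dimethoxy-3-{[(1S,2R,4aR,8aR)-1,2,4a-trimethyl-5-methylidenedecahydronaphthalen-1-yl]methyl}cyclohexa-2,5-diene-1,4-dione | C=C1CCC[C@@H]2[C@@](C)(CC3=C(OC)C(=O)C=C(OC)C3=O)[C@H](C)CC[C@@]12C | intermediate
27 | 2-hydroxy-5-methoxy-3-{[(1S,2R,4aR,8aR)-1,2,4a-trimethyl-5-methylidenedecahydronaphthalen-1-yl]methyl}cyclohexa-2,5-diene-1,4-dione | C=C1CCC[C@@H]2[C@@](C)(CC3=C(O)C(=O)C=C(OC)C3=O)[C@H](C)CC[C@@]12C | target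

## Step count and least certain steps

Total: 15 steps. Longest linear sequence: 15 steps (from 1; 2, 5 and 6 enter in steps 1 and 2).

Step 9 (key step). The most likely failure is poor facial discrimination at C9, that is, bonding through the enamine face that turns the arylmethyl group toward C5. Slow enamine formation from the hindered α-branched aldehyde could also let reversible amine addition to the enone dominate. Fallback, from 17 to 20: the aldehyde is converted with t-BuMe2SiOTf and Et3N (CH2Cl2, −78 °C) into the tert-butyldimethylsilyl enol ether F1; the enone cannot enolise toward C5 and stays intact. Me2AlCl (CH2Cl2, −78 °C) then activates the enone for an intramolecular Mukaiyama–Michael addition, and aqueous work-up gives 20. The nucleophile is now a neutral silyl enol ether in a Lewis-acid-bound, irreversible closure, so its facial preference is set differently and can be tuned through the silyl group.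

Step 2. The aluminium enolate of a tetrasubstituted enolate is a weak aldol donor, so slow or reversible addition to 6 and proton transfer can take over. Transfer of methyl in place of the hindered alkenyl group, and loss of enantioselectivity on an α-substituted enone, are further hazards that would first be met by changing the ligand. Fallback, from 9 to 10: the enolate is acetylated in the flask with Ac2O to the enol acetate F2, which is isolated. MeLi (2 equiv, THF, 0 °C) regenerates the regiodefined lithium enolate, ZnCl2 is added, and 6 is introduced at −78 °C to give 10. This separates the asymmetric addition from the aldol and uses a zinc enolate of proven aldol reactivity.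

Step 6. The 1,1-disubstituted alkene is flanked by a branched ring carbon and an ortho-disubstituted benzyl group, so hydroboration may be slow, and forcing conditions would start to consume the propenyl alkene. Fallback, from 13 to 17, without hydroboration: Bu4NF removes the silyl group to give the allylic alcohol F3, and DMP oxidation gives the enone F4. mCPBA (NaHCO3, CH2Cl2, 0 °C) then epoxidises the only electron-rich alkene to the epoxide F5, and a Meinwald rearrangement (BF3·OEt2, CH2Cl2, −78 °C) shifts hydride to give the aldehyde 17.

Step 10. Hydrazone formation at the C6 ketone beside quaternary C5 may be incomplete, and hot hydroxide can then open ring B by retro-Michael cleavage. Fallback, from 20 to 23: ethane-1,2-dithiol and BF3·OEt2 convert both carbonyls to dithiolanes and cleave the MOM ether in the same operation, giving the bis(dithiolane) alcohol F6. Raney Ni (EtOH, reflux) desulfurises it to 23, so step 11 is no longer needed.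

Step 15. Protonation of the exocyclic alkene, leading to migration of the double bond into ring A or closure onto the enol oxygen, may compete with hydrolysis; attack at the wrong methoxy group is the second hazard. Fallback, from 26 to 27, without acid: NaOH (aq)/THF hydrolyses both vinylogous esters to the 2,5-dihydroxyquinone F7. One equivalent of Me3SiCHN2 (MeOH/toluene, 0 °C) then methylates the C5′ oxygen, which is remote from the neopentyl-type side chain and the more accessible of the two.

## Further compounds

F1 | step 9 | (2E)-1-[(1R,2R,6R)-6-[1-(tert-butyldimethylsilyloxy)-3-(2,3,5,6-tetramethoxyphenyl)prop-1-en-2-yl]-2-(methoxymethoxy)-1-methylcyclohexyl]but-2-en-1-one | COCO[C@@H]1CCC[C@H](C(=CO[Si](C)(C)C(C)(C)C)Cc2c(OC)c(OC)cc(OC)c2OC)[C@@]1(C)C(=O)/C=C/C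
F2 | step 2 | (3R)-2-methyl-3-[3-(2,3,5,6-tetramethoxyphenyl)prop-1-en-2-yl]cyclohex-1-en-1-yl acetate | CC(=O)OC1=C(C)[C@@H](C(=C)Cc2c(OC)c(OC)cc(OC)c2OC)CCC1
F3 | step 6 | (E)-1-[(1S,2R,6R)-2-(methoxymethoxy)-1-methyl-6-[3-(2,3,5,6-tetramethoxyphenyl)prop-1-en-2-yl]cyclohexyl]but-2-en-1-ol | COCO[C@@H]1CCC[C@H](C(=C)Cc2c(OC)c(OC)cc(OC)c2OC)[C@@]1(C)C(O)/C=C/C
F4 | step 6 | (2E)-1-[(1R,2R,6R)-2-(methoxymethoxy)-1-methyl-6-[3-(2,3,5,6-tetramethoxyphenyl)prop-1-en-2-yl]cyclohexyl]but-2-en-1-one | COCO[C@@H]1CCC[C@H](C(=C)Cc2c(OC)c(OC)cc(OC)c2OC)[C@@]1(C)C(=O)/C=C/C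
F5 | step 6 | (2E)-1-[(1R,2R,6S)-2-(methoxymethoxy)-1-methyl-6-{2-[(2,3,5,6-tetramethoxyphenyl)methyl]oxiran-2-yl}cyclohexyl]but-2-en-1-one, both epoxide epimers | COCO[C@@H]1CCC[C@H](C2(Cc3c(OC)c(OC)cc(OC)c3OC)CO2)[C@@]1(C)C(=O)/C=C/C
F6 | step 10 | bis(1,3-dithiolane) of the C4-hydroxy analogue of 20 (spiro-dithiolane at C6, 1,3-dithiolan-2-yl at C9, free 4R hydroxyl) | O[C@@H]1CCC[C@@H]2[C@@](C3SCCS3)(Cc3c(OC)c(OC)cc(OC)c3OC)[C@H](C)CC3(SCCS3)[C@@]12C
F7 | step 15 | 2,5-dihydroxy-3-{[(1S,2R,4aR,8aR)-1,2,4a-trimethyl-5-methylidenedecahydronaphthalen-1-yl]methyl}cyclohexa-2,5-diene-1,4-dione | C=C1CCC[C@@H]2[C@@](C)(CC3=C(O)C(=O)C=C(O)C3=O)[C@H](C)CC[C@@]12C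
A1 | alternative 1 | methyl (2E,6R,7S,8E)-3,6,7-trimethyl-7-[(2,3,5,6-tetramethoxyphenyl)methyl]undeca-2,8,10-trienoate | C=C/C=C/[C@@](C)(Cc1c(OC)c(OC)cc(OC)c1OC)[C@H](C)CC/C(C)=C/C(=O)OC
A2 | alternative 1 | methyl (1R,4aR,5S,6R,8aR)-5,6,8a-trimethyl-5-[(2,3,5,6-tetramethoxyphenyl)methyl]-1,2,4a,5,6,7,8,8a-octahydronaphthalene-1-carboxylate | COC(=O)[C@@H]1CC=C[C@@H]2[C@@](C)(Cc3c(OC)c(OC)cc(OC)c3OC)[C@H](C)CC[C@@]12C
A3 | alternative 2 | (1S,2S,4aR,8aR)-2,5,5,8a-tetramethyl-1-[(2,3,5,6-tetramethoxyphenyl)methyl]decahydronaphthalen-2-ol | CC1(C)CCC[C@@]2(C)[C@H](Cc3c(OC)c(OC)cc(OC)c3OC)[C@@](C)(O)CC[C@H]12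
A4 | alternative 2 | 3-{[(1S,2R,4aR,8aR)-1,2,4a-trimethyl-5-methylidenedecahydronaphthalen-1-yl]methyl}-1,2,4,5-tetramethoxybenzene (identical with 25) | C=C1CCC[C@@H]2[C@@](C)(Cc3c(OC)c(OC)cc(OC)c3OC)[C@H](C)CC[C@@]12C
A5 | alternative 3 | 3-[(2S,3R)-5-bromo-2,3-dimethyl-1-(2,3,5,6-tetramethoxyphenyl)pentan-2-yl]-2-methylphenol | Cc1c(O)cccc1[C@@](C)(Cc1c(OC)c(OC)cc(OC)c1OC)[C@H](C)CCBr
A6 | alternative 3 | (5S,6R,8aR)-5,6,8a-trimethyl-5-[(2,3,5,6-tetramethoxyphenyl)methyl]-6,7,8,8a-tetrahydronaphthalen-1(5H)-one | O=C1C=CC=C2[C@@](C)(Cc3c(OC)c(OC)cc(OC)c3OC)[C@H](C)CC[C@@]12C
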